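**Plan**

1. Retrosynthesis (caryophyllane numbering for the terpene carbons: C1/C9 ring fusion, C4 carries the methyl, C8 the exocyclic methylene, C11 the gem-dimethyl). The dihydropyran is cut first at O–C4 and C5–CH2 (retro hetero-Diels–Alder) into (−)-β-caryophyllene 16 and o-quinone methide 22. Then C8=CH2 is cut to ketone 15, and then the C6–C7 bond of the nine-membered ring, whose two ends stay joined through a CO2 tether in the eleven-membered allyl β-keto lactone 14. Last come the lactone C–O bond, the C7–C8 Claisen bond, the C4-methyl and C5–C6 bonds, and the six-membered ring of a cyclohexenone–isobutene photoadduct.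
2. Enabling feature: C7 is alpha to C8 (a masked ketone), and C6 is bonded to C5, which with C4 forms the fusion bond of the pyran and nine-membered rings and is an E alkene before the cycloaddition. C6–C7 is therefore the bond between an enolate carbon and the primary end of the C4–C5–C6 allyl unit, the central bond of the 1,5-diene C15=C8–C7–C6–C5=C4 of the nine-membered ring.
3. Forward order: cyclobutane ([2+2]); six-membered ring opened; side chains grown; eleven-membered lactone closed; contraction to the nine-membered carbocycle with loss of CO2; methylenation; dihydropyran last, by cycloaddition with the separately made acylphloroglucinol unit.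
4. Stereochemistry: C1 from the catalyst-controlled photocycloaddition; C9 by equilibration to the trans ester; E-C4=C5 from syn-carboalumination, kept through the π-allyl stage; C4 and C5 from suprafacial cycloaddition on the outer face of the E alkene under control of C1/C9; the acyl stereocentre from (S)-2-methylbutanoic acid.

Key step: step 8

Assumption: the enantiomer of the prolinol-derived oxazaborolidine–AlBr3 Lewis acid is taken to be the one whose shielding of an enone face leads to the (6R) photoadduct.

**Route**

Step 1
Reactants: 1 cyclohex-2-en-1-one; 2 2-methylpropene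
Product: 4 (1R,6R)-7,7-dimethylbicyclo[4.2.0]octan-2-one (cis-fused), via trans-fused ketone 3 (not isolated)
Conditions: 2 (excess), AlBr3 adduct of the appropriate enantiomer of 3,3-bis(3,5-dimethylphenyl)-1-(2,4,6-trifluorophenyl)tetrahydro-1H,3H-pyrrolo[1,2-c][1,3,2]oxazaborole (50 mol%), CH2Cl2, −75 °C, hν (366 nm); then basic Al2O3, CH2Cl2, rt
Reagents that add atoms: none
Why: Enantioselective enone–alkene [2+2] photocycloaddition in which the chiral Lewis acid binds the enone carbonyl, shifts its absorption so that the complexed enone is the one excited, and shields one face of the β-carbon, so that isobutene should add head-to-tail and set C6 (later C1 of the terpene) as R, while the alumina treatment epimerises the α-bridgehead of trans-fused adduct 3 to the more stable cis-fused ketone 4.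

Step 2
Reactants: 4 (1R,6R)-7,7-dimethylbicyclo[4.2.0]octan-2-one
Product: 5 trimethyl{[(1R,6R)-7,7-dimethylbicyclo[4.2.0]oct-2-en-2-yl]oxy}silane
Conditions: LiN(iPr)2, THF, −78 °C; then Me3SiCl, Et3N, −78 → 0 °C
Reagents that add atoms: chlorotrimethylsilane (C[Si](C)(C)Cl)
Why: Kinetic enolisation with the hindered amide base should occur at the C3 methylene and not at the cyclobutane bridgehead (a ring-fusion enolate is strained), and O-silylation gives the silyl enol ether without touching a stereocentre.

Step 3
Reactants: 5 trimethyl{[(1R,6R)-7,7-dimethylbicyclo[4.2.0]oct-2-en-2-yl]oxy}silane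
Product: 7 methyl (1R,2R)-3,3-dimethyl-2-(3-oxopropyl)cyclobutane-1-carboxylate, via aldehyde acid 6 (not isolated)
Conditions: O3, CH2Cl2/MeOH, −78 °C; Me2S, −78 °C → rt; then Me3SiCHN2, PhMe/MeOH, 0 °C
Reagents that add atoms: ozone ([O-][O+]=O); trimethylsilyldiazomethane (C[Si](C)(C)C=[N+]=[N-])
Why: Ozonolysis of the silyl enol ether cleaves C2–C3 into a silyl ester (methanolysed to the acid) and, after reduction of the methoxy hydroperoxide by Me2S, an aldehyde, and the diazoalkane esterifies only the acid, the two ring stereocentres being untouched.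

Step 4
Reactants: 7 methyl (1R,2R)-3,3-dimethyl-2-(3-oxopropyl)cyclobutane-1-carboxylate
Product: 9 methyl (1S,2R)-2-(but-3-yn-1-yl)-3,3-dimethylcyclobutane-1-carboxylate (trans), via cis alkyne ester 8 (not isolated)
Conditions: dimethyl (1-diazo-2-oxopropyl)phosphonate, K2CO3, MeOH, 0 °C → rt; then NaOMe (0.5 equiv), MeOH, 55 °C
Reagents that add atoms: dimethyl (1-diazo-2-oxopropyl)phosphonate (COP(=O)(OC)C(=[N+]=[N-])C(C)=O)
Why: Seyferth–Gilbert homologation with the Ohira–Bestmann reagent turns the aldehyde into the terminal alkyne, and methoxide then equilibrates the ester α-carbon to the thermodynamically preferred trans-1,2-disubstituted cyclobutane, the neighbouring centre staying fixed.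

Step 5
Reactants: 9 methyl (1S,2R)-2-(but-3-yn-1-yl)-3,3-dimethylcyclobutane-1-carboxylate
Product: 11 methyl (1S,2R)-2-[(3E)-5-hydroxy-3-methylpent-3-en-1-yl]-3,3-dimethylcyclobutane-1-carboxylate, via alkenylalane 10 (not isolated)
Conditions: AlMe3 (3 equiv), Cp2ZrCl2 (25 mol%), CH2Cl2, 0 °C → rt; then (CH2O)n, 0 °C → rt; aqueous potassium sodium tartrate
Reagents that add atoms: trimethylaluminium (C[Al](C)C); formaldehyde, as paraformaldehyde (C=O)
Why: Negishi carboalumination adds methyl and aluminium syn across the terminal alkyne with aluminium on the terminal carbon, and hydroxymethylation of the alkenylalane with retention fixes the E trisubstituted alkene, the methyl ester not being expected to react with AlMe3 at or below room temperature.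

Step 6
Reactants: 11 methyl (1S,2R)-2-[(3E)-5-hydroxy-3-methylpent-3-en-1-yl]-3,3-dimethylcyclobutane-1-carboxylate
Product: 12 tert-butyl 3-{(1S,2R)-2-[(3E)-5-hydroxy-3-methylpent-3-en-1-yl]-3,3-dimethylcyclobutyl}-3-oxopropanoate
Conditions: tert-butyl acetate and LiN(iPr)2 (4 equiv each), THF, −78 °C; add 11, −78 → −20 °C; aqueous NH4Cl
Reagents that add atoms: tert-butyl acetate (CC(=O)OC(C)(C)C)
Why: Crossed Claisen condensation of the methyl ester with excess lithium enolate of tert-butyl acetate (one equivalent is taken by the hydroxyl, one by the acidic product) gives the β-keto ester, and any epimerisation alpha to the new ketone returns the favoured trans isomer.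

Step 7
Reactants: 12 tert-butyl 3-{(1S,2R)-2-[(3E)-5-hydroxy-3-methylpent-3-en-1-yl]-3,3-dimethylcyclobutyl}-3-oxopropanoate
Product: 14 (1S,7E,11R)-8,12,12-trimethyl-5-oxabicyclo[9.2.0]tridec-7-ene-2,4-dione, via acylketene 13 (not isolated)
Conditions: PhMe, 110 °C, syringe-pump addition to 1 mM final concentration, tert-butanol distilled off
Reagents that add atoms: none
Why: Thermolysis of the tert-butyl β-keto ester expels tert-butanol to give acylketene 13, which the primary allylic alcohol should capture at high dilution (acylketene macrolactonisation) to close the eleven-membered β-keto lactone without affecting a stereocentre or the alkene geometry.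

Step 8
Reactants: 14 (1S,7E,11R)-8,12,12-trimethyl-5-oxabicyclo[9.2.0]tridec-7-ene-2,4-dione
Product: 15 (1R,4E,9S)-4,11,11-trimethylbicyclo[7.2.0]undec-4-en-8-one
Conditions: Pd(PPh3)4 (10 mol%), degassed THF, 2 mM, 25 → 50 °C
Reagents that add atoms: none
Why: Proposed new method: zerovalent palladium ionises the allylic C6–O bond of the lactone to an (η3-allyl)palladium β-keto carboxylate whose two ions stay joined by the chain C4–C3–C2–C1–C9–C8; loss of CO2 unveils the C7 enolate (or C7 is allylated before CO2 leaves), and C7–C6 bond formation contracts the eleven-membered lactone to the nine-membered carbocycle, with CO2 as a traceless tether. The closest known reaction type is the palladium-catalysed decarboxylative allylation of allyl β-keto esters (palladium-catalysed Carroll reaction), which turns geranyl acetoacetate into geranylacetone with linear regiochemistry and retained E geometry, together with the intramolecular Tsuji–Trost alkylation used for eight- and nine-membered carbocycles. The nine-membered ring closes in the endo sense with respect to the allyl unit (C4, C5 and C6 all become ring atoms), the 7-exo closure at C4 being the alternative to suppress. No new stereocentre is formed; the E geometry of C4=C5 is inherited from the syn π-allyl complex, which cannot exchange its C4 substituents without a σ-complex at the tertiary carbon, and C9, now alpha to the ketone, can only relax to the trans ring fusion already present. The step needs attack at C6 and not C4, which the bulk of the triphenylphosphine complex should secure against formation of a quaternary centre, and cyclisation over oligomerisation, which high dilution and the generation of both reacting ions within one molecule should secure.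

Step 9
Reactants: 15 (1R,4E,9S)-4,11,11-trimethylbicyclo[7.2.0]undec-4-en-8-one
Product: 16 (−)-β-caryophyllene [(1R,4E,9S)-4,11,11-trimethyl-8-methylidenebicyclo[7.2.0]undec-4-ene]
Conditions: Ph3PCH3Br, KOtBu, THF, 0 → 50 °C
Reagents that add atoms: methyltriphenylphosphonium bromide (C[P+](c1ccccc1)(c1ccccc1)c1ccccc1.[Br-])
Why: Wittig methylenation of the nine-membered ketone with the non-stabilised ylide installs the exocyclic methylene, the basic medium being able only to hold C9 in the more stable trans-fused form and leaving the E alkene untouched.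

Step 10
Reactants: 17 (S)-2-methylbutanoic acid; 18 phloroglucinol
Product: 20 (2S)-2-methyl-1-(2,4,6-trihydroxyphenyl)butan-1-one, via acid chloride 19 (not isolated)
Conditions: (COCl)2, DMF (cat.), CH2Cl2, 0 °C → rt, evaporation; then 18, AlCl3 (4 equiv), PhNO2, 0 → 40 °C
Reagents that add atoms: none
Why: Acid chloride formation and Friedel–Crafts C-acylation of the electron-rich triol, which should stop at monoacylation because the aryl ketone is deactivated and chelated to aluminium, the temperature being kept at or below 40 °C so that the α-stereocentre carried over from 17 is not enolised.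

Step 11
Reactants: 20 (2S)-2-methyl-1-(2,4,6-trihydroxyphenyl)butan-1-one
Product: 21 3,5-dihydroxy-4,6,6-trimethyl-2-[(2S)-2-methylbutanoyl]cyclohexa-2,4-dien-1-one
Conditions: NaOMe (3.2 equiv), MeI (3.2 equiv), MeOH, 0 °C → rt
Reagents that add atoms: iodomethane (CI)
Why: Dearomative C-methylation of the phloroglucinol polyanion, in which two methyl groups enter at one free ring carbon and the third at the other, the side-chain α-carbon being protected from enolisation because the negative charge resides in the ring.

Step 12
Reactants: 21 3,5-dihydroxy-4,6,6-trimethyl-2-[(2S)-2-methylbutanoyl]cyclohexa-2,4-dien-1-one; 16 (−)-β-caryophyllene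
Product: 23 target meroterpenoid (caryophyllane 1R,4R,5S,9S; acyl 2S), via o-quinone methide 22 (not isolated)
Conditions: 16 (2 equiv), Ag2O (1.5 equiv), TEMPO (20 mol%), PhMe, rt, dark
Reagents that add atoms: none
Why: Ag2O/TEMPO dehydrogenation of the ring C-methyl group gives o-quinone methide 22, which should undergo an inverse-demand hetero-Diels–Alder reaction with the strained E C4=C5 bond of 16 (not the exocyclic methylene), the carbonyl oxygen next to the gem-dimethyl carbon bonding to the more substituted C4 and the methylene to C5; suprafacial addition to the outer face of the E alkene, the face that also leads to the 4R,5R epoxide, sets 4R,5S relative to the fixed 1R,9S centres, and the adduct from the other ring conformer is removed by chromatography.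

**Compound list**

1 | cyclohex-2-en-1-one | O=C1C=CCCC1 | starting material
2 | 2-methylpropene (isobutene) | CC(C)=C | starting material
3 | (1S,6R)-7,7-dimethylbicyclo[4.2.0]octan-2-one (trans-fused photoadduct) | O=C1CCC[C@@H]2[C@@H]1CC2(C)C | intermediate (not isolated)
4 | (1R,6R)-7,7-dimethylbicyclo[4.2.0]octan-2-one (cis-fused) | O=C1CCC[C@@H]2[C@H]1CC2(C)C | intermediate
5 | trimethyl{[(1R,6R)-7,7-dimethylbicyclo[4.2.0]oct-2-en-2-yl]oxy}silane | C[Si](C)(C)OC1=CCC[C@@H]2[C@H]1CC2(C)C | intermediate
6 | (1R,2R)-3,3-dimethyl-2-(3-oxopropyl)cyclobutane-1-carboxylic acid | O=CCC[C@@H]1[C@H](C(=O)O)CC1(C)C | intermediate (not isolated)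
7 | methyl (1R,2R)-3,3-dimethyl-2-(3-oxopropyl)cyclobutane-1-carboxylate | O=CCC[C@@H]1[C@H](C(=O)OC)CC1(C)C | intermediate
8 | methyl (1R,2R)-2-(but-3-yn-1-yl)-3,3-dimethylcyclobutane-1-carboxylate (cis) | C#CCC[C@@H]1[C@H](C(=O)OC)CC1(C)C | intermediate (not isolated)
9 | methyl (1S,2R)-2-(but-3-yn-1-yl)-3,3-dimethylcyclobutane-1-carboxylate (trans) | C#CCC[C@@H]1[C@@H](C(=O)OC)CC1(C)C | intermediate
10 | methyl (1S,2R)-2-[(3E)-4-(dimethylalumanyl)-3-methylbut-3-en-1-yl]-3,3-dimethylcyclobutane-1-carboxylate | C[Al](C)/C=C(\C)CC[C@@H]1[C@@H](C(=O)OC)CC1(C)C | intermediate (not isolated)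
11 | methyl (1S,2R)-2-[(3E)-5-hydroxy-3-methylpent-3-en-1-yl]-3,3-dimethylcyclobutane-1-carboxylate | OC/C=C(\C)CC[C@@H]1[C@@H](C(=O)OC)CC1(C)C | intermediate
12 | tert-butyl 3-{(1S,2R)-2-[(3E)-5-hydroxy-3-methylpent-3-en-1-yl]-3,3-dimethylcyclobutyl}-3-oxopropanoate | OC/C=C(\C)CC[C@@H]1[C@@H](C(=O)CC(=O)OC(C)(C)C)CC1(C)C | intermediate
13 | 3-{(1S,2R)-2-[(3E)-5-hydroxy-3-methylpent-3-en-1-yl]-3,3-dimethylcyclobutyl}-3-oxoprop-1-en-1-one (acylketene) | OC/C=C(\C)CC[C@@H]1[C@@H](C(=O)C=C=O)CC1(C)C | intermediate (not isolated)
14 | (1S,7E,11R)-8,12,12-trimethyl-5-oxabicyclo[9.2.0]tridec-7-ene-2,4-dione | O=C1CC(=O)OC/C=C(\C)CC[C@@H]2[C@@H]1CC2(C)C | intermediate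
15 | (1R,4E,9S)-4,11,11-trimethylbicyclo[7.2.0]undec-4-en-8-one | O=C1CC/C=C(\C)CC[C@@H]2[C@@H]1CC2(C)C | intermediate
16 | (−)-β-caryophyllene, (1R,4E,9S)-4,11,11-trimethyl-8-methylidenebicyclo[7.2.0]undec-4-ene | C=C1CC/C=C(\C)CC[C@@H]2[C@@H]1CC2(C)C | intermediate
17 | (S)-2-methylbutanoic acid | CC[C@H](C)C(=O)O | starting material
18 | phloroglucinol (benzene-1,3,5-triol) | Oc1cc(O)cc(O)c1 | starting material
19 | (S)-2-methylbutanoyl chloride | CC[C@H](C)C(=O)Cl | intermediate (not isolated)
20 | (2S)-2-methyl-1-(2,4,6-trihydroxyphenyl)butan-1-one | CC[C@H](C)C(=O)c1c(O)cc(O)cc1O | intermediate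
21 | 3,5-dihydroxy-4,6,6-trimethyl-2-[(2S)-2-methylbutanoyl]cyclohexa-2,4-dien-1-one | CC1=C(O)C(C)(C)C(=O)C(C(=O)[C@@H](C)CC)=C1O | intermediate
22 | 5-hydroxy-2,2-dimethyl-6-methylidene-4-[(2S)-2-methylbutanoyl]cyclohex-4-ene-1,3-dione (o-quinone methide) | C=C1C(=O)C(C)(C)C(=O)C(C(=O)[C@@H](C)CC)=C1O | intermediate (not isolated)
23 | target: dihydropyran-fused adduct of (−)-β-caryophyllene (caryophyllane 1R,4R,5S,9S, C8 methylene retained) with the enolised 2,2-dimethyl-4-[(2S)-2-methylbutanoyl]cyclohexanetrione unit | C=C1CC[C@H]2CC3=C(O[C@]2(C)CC[C@@H]2[C@@H]1CC2(C)C)C(C)(C)C(=O)C(C(=O)[C@@H](C)CC)=C3O | target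

**Step count and risks**

Total steps: 12. Longest linear sequence: 10 steps (steps 1–9 and 12); steps 10 and 11 form the second branch.

Steps most likely to fail:

1. Step 8 (proposed new method). The tethered allyl and enolate ends may recombine at C4 to give a seven-membered ring with a quaternary vinyl centre, the allyl unit may lose a proton to give a diene and the methyl ketone, coupling may occur between molecules, and the E geometry may leak to Z at the π-allyl stage. The fallback sets out from 12 and uses a stabilised carbanion in a known medium-ring allylic alkylation, with the activating group removed afterwards. Methyl chloroformate and pyridine in CH2Cl2 convert the hydroxyl into the allylic methyl carbonate F1. Pd(PPh3)4 in THF at high dilution ionises the carbonate, the released methoxide deprotonates the β-keto ester, and Tsuji–Trost alkylation at the primary allyl terminus closes the nine-membered ring to the cyclic tert-butyl β-keto ester F2 (both C7 epimers serve). Heating F2 in wet DMSO at 150 °C removes isobutene and CO2, and the route is rejoined at 15.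

2. Step 7. Capture of the acylketene by a second molecule, ketene dimerisation, or recapture by tert-butanol may outrun closure of the strained eleven-membered ring. The fallback sets out from 11 and closes the ring through the C7–C8 bond instead of the ester C–O bond. Acetic anhydride and pyridine give the allylic acetate F3. Slow addition of F3 to LiN(SiMe3)2 in THF at high dilution (−78 → 0 °C) generates the acetate enolate, which attacks the ring ester in a Dieckmann-type macrocyclising Claisen condensation; formation of the stabilised β-dicarbonyl enolate drives the equilibrium, and acidification returns the route at 14.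

3. Step 5. Methyl transfer from aluminium to the ester carbonyl may compete with carboalumination, and slow capture of the alkenylalane by formaldehyde may end in protodealumination. The fallback sets out from 9 and builds the same E allylic alcohol by ester-tolerant boron chemistry. Copper-catalysed methylboration (CuCl/Xantphos cat., B2pin2, NaOtBu, MeI, THF) adds boron and methyl syn across the alkyne to give the (E)-alkenylboronate F4. Matteson homologation (BrCH2Cl, n-BuLi, THF, −78 °C → rt) inserts one carbon with retention of geometry to give the allylboronate F5, and oxidation with NaBO3·4H2O in THF/water returns the route at 11.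

**Further compounds**

F1 | step 8 | tert-butyl 3-{(1S,2R)-2-[(3E)-5-(methoxycarbonyloxy)-3-methylpent-3-en-1-yl]-3,3-dimethylcyclobutyl}-3-oxopropanoate | COC(=O)OC/C=C(\C)CC[C@@H]1[C@@H](C(=O)CC(=O)OC(C)(C)C)CC1(C)C
F2 | step 8 | tert-butyl (1R,4E,9S)-4,11,11-trimethyl-8-oxobicyclo[7.2.0]undec-4-ene-7-carboxylate (C7 epimers) | O=C1C(C(=O)OC(C)(C)C)C/C=C(\C)CC[C@@H]2[C@@H]1CC2(C)C
F3 | step 7 | methyl (1S,2R)-2-[(3E)-5-acetoxy-3-methylpent-3-en-1-yl]-3,3-dimethylcyclobutane-1-carboxylate | CC(=O)OC/C=C(\C)CC[C@@H]1[C@@H](C(=O)OC)CC1(C)C
F4 | step 5 | methyl (1S,2R)-3,3-dimethyl-2-[(3E)-3-methyl-4-(4,4,5,5-tetramethyl-1,3,2-dioxaborolan-2-yl)but-3-en-1-yl]cyclobutane-1-carboxylate | CC1(C)OB(/C=C(\C)CC[C@@H]2[C@@H](C(=O)OC)CC2(C)C)OC1(C)C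
F5 | step 5 | methyl (1S,2R)-3,3-dimethyl-2-[(3E)-3-methyl-5-(4,4,5,5-tetramethyl-1,3,2-dioxaborolan-2-yl)pent-3-en-1-yl]cyclobutane-1-carboxylate | CC1(C)OB(C/C=C(\C)CC[C@@H]2[C@@H](C(=O)OC)CC2(C)C)OC1(C)C
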